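## Retrosynthetic overview
Benzofuran numbering is used: O1, C2, C3, C3a, C4–C7, C7a.

1. The carbocycle C3a–C4–C5–C6–C7–C7a is closed last. C4=C5 comes from an intramolecular HWE reaction between a formyl group (C4) on quaternary C3a and an α‑methoxy‑β‑ketophosphonate (C5–C6) on the C7a side chain.
2. Key cut: in the oxolane O1–C2–C3–C3a–C7a, the aryl (C2), methyl (C3), C4 (on C3a) and C7 (on C7a) all lie on one face, and allyl‑bearing quaternary C3a sits next to the CH carbon C4. This is the signature of a Prins–pinacol product. C2–C3 and C3a–C7a are made in one operation from an open‑chain (Z)‑allylic diol acetal, and C7a alone sets C2, C3 and C3a.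
3. The acetal carbon (future C2) and the veratryl ring are the 3,4‑dimethoxybenzyl (DMB) protecting group of the C7a oxygen, oxidised in place with DDQ.
4. The open chain comes from three pieces: (S)‑malate (C4, C7a, C7, C6), (Z)‑4‑iodohexa‑1,4‑diene (C3, CH3, C3a, allyl) and a (methoxymethyl)phosphonate (C5, OMe).
5. Ring order: oxolane (step 7), then cyclohexenone (step 8).

Key step: step 7

Assumption: the target SMILES reads as (2S,3R,3aR,7aS). Centres that are erased later (carbinol C4, the acetal carbon before step 7, phosphonate carbon C5) are carried as epimer mixtures and left undefined in the SMILES.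

## Route

Step 1
Reactants: 1 dimethyl (S)-malate; 2 3,4-dimethoxybenzyl bromide
Product: 3 dimethyl (2S)-2-[(3,4-dimethoxyphenyl)methoxy]butanedioate
Conditions: Ag2O, 4 Å MS, CH2Cl2, rt, dark
Reagents that add atoms: none
Why: Silver(I)-oxide-promoted Williamson-type O-benzylation runs without strong base, so the malate stereocentre (future C7a) should be untouched and β-elimination to fumarate avoided.

Step 2
Reactants: 3 dimethyl (2S)-2-[(3,4-dimethoxyphenyl)methoxy]butanedioate
Product: 4 methyl (3S)-3-[(3,4-dimethoxyphenyl)methoxy]-4-oxobutanoate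
Conditions: MgBr2·OEt2, then DIBAL-H (1 equiv), CH2Cl2, −78 °C; Rochelle salt work-up
Reagents that add atoms: none
Why: Chelation-activated DIBAL-H half-reduction; Mg(II) binds the ether oxygen and the adjacent ester carbonyl in a five-membered chelate, so only the α-alkoxy ester should go to the aldehyde (future C4), and no stereocentre is formed.

Step 3
Reactants: 5 but-3-en-1-yl(triphenyl)phosphonium bromide; 6 acetaldehyde
Product: 10 (4Z)-4-iodohexa-1,4-diene, via butenylidene ylide 7 (not isolated), via iodophosphonium iodide 8 (not isolated), via iodo ylide 9 (not isolated)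
Conditions: n-BuLi, THF, rt; added to I2, THF, −78 °C; NaHMDS, −20 °C; 6, −78 °C
Reagents that add atoms: iodine, II
Why: Stork–Zhao-type α-iodo Wittig olefination; the kinetic oxaphosphetane should place the aldehyde methyl cis to iodine, which fixes the alkene geometry that later becomes the C2/C3-cis relationship.

Step 4
Reactants: 10 (4Z)-4-iodohexa-1,4-diene; 4 methyl (3S)-3-[(3,4-dimethoxyphenyl)methoxy]-4-oxobutanoate
Product: 13 (4S)-4-[(3,4-dimethoxyphenyl)methoxy]-5-[(2Z)-hexa-2,5-dien-3-yl]oxolan-2-one (C5 epimers), via alkenyllithium 11 (not isolated), via hydroxy ester 12 (not isolated)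
Conditions: t-BuLi (2 equiv), Et2O, −78 °C; 4, −78 °C; AcOH quench; then PPTS (cat.), CH2Cl2, rt
Reagents that add atoms: none
Why: Iodine–lithium exchange keeps the alkene geometry, 1,2-addition to the aldehyde outruns attack on the ester (Felkin–Anh, anti epimer expected to dominate) and the γ-hydroxy ester lactonises; the new carbinol centre C4 needs no control because step 7 erases it.

Step 5
Reactants: 13 (4S)-4-[(3,4-dimethoxyphenyl)methoxy]-5-[(2Z)-hexa-2,5-dien-3-yl]oxolan-2-one; 14 diethyl (methoxymethyl)phosphonate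
Product: 16 diethyl [(4S,6Z)-4-[(3,4-dimethoxyphenyl)methoxy]-5-hydroxy-1-methoxy-2-oxo-6-(prop-2-en-1-yl)oct-6-en-1-yl]phosphonate, via lithiated phosphonate 15 (not isolated)
Conditions: 14 (2.5 equiv), LDA (2.5 equiv), THF, −78 °C; 13, −78 → −40 °C; AcOH quench
Reagents that add atoms: none
Why: Corey–Kwiatkowski acylation of a lithiated phosphonate by a lactone; the β-ketophosphonate is deprotonated at once to its stabilised enolate, which should stop a second addition, and the new centre C5 is lost in step 8.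

Step 6
Reactants: 16 diethyl [(4S,6Z)-4-[(3,4-dimethoxyphenyl)methoxy]-5-hydroxy-1-methoxy-2-oxo-6-(prop-2-en-1-yl)oct-6-en-1-yl]phosphonate
Product: 17 diethyl {3-[(4S)-2-(3,4-dimethoxyphenyl)-5-[(2Z)-hexa-2,5-dien-3-yl]-1,3-dioxolan-4-yl]-1-methoxy-2-oxopropyl}phosphonate
Conditions: DDQ (1.2 equiv), 4 Å MS, CH2Cl2 (anhydrous), 0 °C
Reagents that add atoms: none
Why: DDQ-mediated oxidative acetalisation of a benzyl-type ether by a neighbouring hydroxyl; hydride is abstracted from the electron-rich DMB methylene and the C4 hydroxyl traps the cation as the dioxolane, so the protecting group becomes C2 plus the aryl ring, and the acetal centre needs no control.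

Step 7
Reactants: 17 diethyl {3-[(4S)-2-(3,4-dimethoxyphenyl)-5-[(2Z)-hexa-2,5-dien-3-yl]-1,3-dioxolan-4-yl]-1-methoxy-2-oxopropyl}phosphonate
Product: 20 diethyl {3-[(2S,3S,4R,5S)-5-(3,4-dimethoxyphenyl)-3-formyl-4-methyl-3-(prop-2-en-1-yl)oxolan-2-yl]-1-methoxy-2-oxopropyl}phosphonate, via oxocarbenium ion 18 (not isolated), via oxanyl cation 19 (not isolated)
Conditions: SnCl4 (2.5 equiv), CH2Cl2, −78 → −30 °C; cold Et3N/aq NaHCO3 quench
Reagents that add atoms: none
Why: SnCl4 opens the dioxolane at the C2–O(C4) bond to the (E)-aryl oxocarbenium ion 18, C3 of the trisubstituted alkene attacks C2 in a chair-like 6-endo Prins closure (ring O1–C2–C3–C3a–C4–C7a) to give tertiary cation 19, and the oxygen-bearing C7a then migrates from C4 to C3a (pinacol shift), which contracts the oxane to the oxolane O1–C2–C3–C3a–C7a and releases C4 as the formyl group. The closest known reaction type is the acid-promoted Prins–pinacol rearrangement of allylic-diol acetals to 3-acyl- and 3-formyl-tetrahydrofurans, including cases that create a quaternary carbon. C2 is set by the E oxocarbenium ion with aryl and the C7a side chain both equatorial (cis across O1), C3 by the Z alkene, which forces methyl axial and hence cis to aryl, and C3a by the suprafacial shift of C7a (retention at C7a) onto the cation lobe that faces it, which leaves C4 cis to C7, methyl and aryl and puts allyl on the opposite face, so the single malate centre dictates all three new ones. Both C4 epimers and both acetal epimers lose their extra centres on this path, so the step should be stereoconvergent. It needs (i) the trisubstituted alkene and not the terminal allyl alkene as π-nucleophile, secured by ring size (six versus eight) and nucleophilicity, (ii) migration of C7a ahead of H-4 shift or proton loss from the allyl CH2, secured by the α-oxygen on C7a and its alignment in the chair, and (iii) no ionisation of the new benzylic C2–O1 bond, for which the temperature stays low and the quench is cold.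

Step 8
Reactants: 20 diethyl {3-[(2S,3S,4R,5S)-5-(3,4-dimethoxyphenyl)-3-formyl-4-methyl-3-(prop-2-en-1-yl)oxolan-2-yl]-1-methoxy-2-oxopropyl}phosphonate
Product: 21 (2S,3R,3aR,7aS)-2-(3,4-dimethoxyphenyl)-5-methoxy-3-methyl-3a-(prop-2-en-1-yl)-3,3a,7,7a-tetrahydro-1-benzofuran-6(2H)-one
Conditions: LiCl, DBU, MeCN (dilute), 0 °C → rt
Reagents that add atoms: none
Why: Intramolecular Horner–Wadsworth–Emmons olefination under Masamune–Roush conditions; only the phosphonate C5–H is acidic enough for this base, so C7 is not enolised and O1 is not β-eliminated, the cis formyl/side-chain pair from step 7 allows the six-ring closure, and no stereocentre is touched.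

## Compound list
1 | dimethyl (S)-malate | COC(=O)C[C@H](O)C(=O)OC | starting material
2 | 3,4-dimethoxybenzyl bromide | COc1ccc(CBr)cc1OC | starting material
3 | dimethyl (2S)-2-[(3,4-dimethoxyphenyl)methoxy]butanedioate | COC(=O)C[C@H](OCc1ccc(OC)c(OC)c1)C(=O)OC | intermediate
4 | methyl (3S)-3-[(3,4-dimethoxyphenyl)methoxy]-4-oxobutanoate | COC(=O)C[C@H](OCc1ccc(OC)c(OC)c1)C=O | intermediate
5 | but-3-en-1-yl(triphenyl)phosphonium bromide | C=CCC[P+](c1ccccc1)(c1ccccc1)c1ccccc1.[Br-] | starting material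
6 | acetaldehyde | CC=O | starting material
7 | (but-3-en-1-ylidene)triphenylphosphorane | C=CCC=P(c1ccccc1)(c1ccccc1)c1ccccc1 | intermediate
8 | (1-iodobut-3-en-1-yl)triphenylphosphonium iodide | C=CCC(I)[P+](c1ccccc1)(c1ccccc1)c1ccccc1.[I-] | intermediate
9 | (1-iodobut-3-en-1-ylidene)triphenylphosphorane | C=CCC(I)=P(c1ccccc1)(c1ccccc1)c1ccccc1 | intermediate
10 | (4Z)-4-iodohexa-1,4-diene | C=CC/C(I)=C/C | intermediate
11 | (2E)-hexa-2,5-dien-3-yllithium (CH3 cis to Li) | C=CC/C([Li])=C/C | intermediate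
12 | methyl (3S,5Z)-3-[(3,4-dimethoxyphenyl)methoxy]-4-hydroxy-5-(prop-2-en-1-yl)hept-5-enoate | COC(=O)C[C@H](OCc1ccc(OC)c(OC)c1)C(O)/C(CC=C)=C\C | intermediate
13 | (4S)-4-[(3,4-dimethoxyphenyl)methoxy]-5-[(2Z)-hexa-2,5-dien-3-yl]oxolan-2-one | O=C1C[C@H](OCc2ccc(OC)c(OC)c2)C(/C(CC=C)=C\C)O1 | intermediate
14 | diethyl (methoxymethyl)phosphonate | CCOP(=O)(COC)OCC | starting material
15 | diethyl [lithio(methoxy)methyl]phosphonate | CCOP(=O)(OCC)C([Li])OC | intermediate
16 | diethyl [(4S,6Z)-4-[(3,4-dimethoxyphenyl)methoxy]-5-hydroxy-1-methoxy-2-oxo-6-(prop-2-en-1-yl)oct-6-en-1-yl]phosphonate | CCOP(=O)(OCC)C(OC)C(=O)C[C@H](OCc1ccc(OC)c(OC)c1)C(O)/C(CC=C)=C\C | intermediate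
17 | diethyl {3-[(4S)-2-(3,4-dimethoxyphenyl)-5-[(2Z)-hexa-2,5-dien-3-yl]-1,3-dioxolan-4-yl]-1-methoxy-2-oxopropyl}phosphonate | CCOP(=O)(OCC)C(OC)C(=O)C[C@@H]1OC(c2ccc(OC)c(OC)c2)OC1/C(CC=C)=C\C | intermediate
18 | (E)-aryl oxocarbenium ion on the C7a oxygen (C4 oxygen drawn as OH; it carries the tin residue) | CCOP(=O)(OCC)C(OC)C(=O)C[C@H](/[O+]=C/c1ccc(OC)c(OC)c1)C(O)/C(CC=C)=C\C | intermediate
19 | 2-aryl-3-methyl-4-allyl-5-hydroxyoxan-4-ylium cation | CCOP(=O)(OCC)C(OC)C(=O)C[C@@H]1O[C@H](c2ccc(OC)c(OC)c2)[C@H](C)[C+](CC=C)C1O | intermediate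
20 | diethyl {3-[(2S,3S,4R,5S)-5-(3,4-dimethoxyphenyl)-3-formyl-4-methyl-3-(prop-2-en-1-yl)oxolan-2-yl]-1-methoxy-2-oxopropyl}phosphonate | C=CC[C@@]1(C=O)[C@H](CC(=O)C(OC)P(=O)(OCC)OCC)O[C@H](c2ccc(OC)c(OC)c2)[C@@H]1C | intermediate
21 | (2S,3R,3aR,7aS)-2-(3,4-dimethoxyphenyl)-5-methoxy-3-methyl-3a-(prop-2-en-1-yl)-3,3a,7,7a-tetrahydro-1-benzofuran-6(2H)-one | C=CC[C@@]12C=C(OC)C(=O)C[C@@H]1O[C@H](c1ccc(OC)c(OC)c1)[C@@H]2C | target

## Step count and risks
Total step count: 8.
Longest linear sequence: 7 (steps 1, 2, 4, 5, 6, 7, 8).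

**Step 7 (key step).**
- The veratryl-stabilised oxocarbenium ion may be too weak an electrophile for the Z alkene, whose methyl must go axial.
- The Lewis acid may ionise the new benzylic C2–O1 bond and erode the C2 configuration toward the 2,3-trans series.
- The tin-chelated ketophosphonate may enolise and compete as a nucleophile.

Fallback: the aryl group is brought in as an external, electronically attenuated aldehyde, and the veratryl ether is restored at the end. From 16, DDQ in wet CH2Cl2 cleaves the DMB ether to diethyl [(4S,6Z)-4,5-dihydroxy-1-methoxy-2-oxo-6-(prop-2-en-1-yl)oct-6-en-1-yl]phosphonate F1. Direct condensation of this diol with commercial 4-formyl-2-methoxyphenyl acetate (BF3·OEt2, MgSO4, then SnCl4, CH2Cl2, low temperature) should pass through a more electrophilic oxocarbenium ion. It should give a less ionisable product, the 4-acetoxy-3-methoxyphenyl formyl-oxolane F2. The LiCl/DBU olefination then gives the acetoxyaryl enone F3. K2CO3/MeOH frees the phenol F4, and MeI/K2CO3 in acetone returns to the route at 21.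

**Step 5.** Deprotonation of the β-alkoxy lactone may eliminate the DMB-oxy group. The ring–chain (hemiketal) equilibrium of 16 may divert the following acetalisation.

Fallback: the acyl donor is changed and the order of acetalisation and acylation is inverted. From 13, Me3Al/MeNHOMe·HCl (non-basic aminolysis) opens the lactone to the hydroxy Weinreb amide (3S,5Z)-3-[(3,4-dimethoxyphenyl)methoxy]-4-hydroxy-N-methoxy-N-methyl-5-(prop-2-en-1-yl)hept-5-enamide F5. DDQ under anhydrous conditions locks the diol as the dioxolane Weinreb amide F6. Acylation of 15 with F6 then returns to the route at 17.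

**Step 8.** Olefination at the neopentyl formyl group may be slow, and prolonged base contact may open the oxolane by retro-oxa-Michael reaction of the product.

Fallback: the ring is closed by aldol condensation of a plain methoxymethyl ketone instead of by olefination. From 13, methoxymethyllithium (from tributyl(methoxymethyl)stannane and n-BuLi, THF, −78 °C) gives the hydroxy ketone (4S,6Z)-4-[(3,4-dimethoxyphenyl)methoxy]-5-hydroxy-1-methoxy-6-(prop-2-en-1-yl)oct-6-en-2-one F7. DDQ gives the dioxolane ketone F8, and SnCl4 gives the keto aldehyde (2S,3S,4R,5S)-5-(3,4-dimethoxyphenyl)-2-(3-methoxy-2-oxopropyl)-4-methyl-3-(prop-2-en-1-yl)oxolane-3-carbaldehyde F9. Piperidinium acetate in warm benzene then closes C4=C5, since only C5 can reach C4 in a six-membered ring. This returns to the route at 21.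

## Further compounds
F1 | step 7 | diethyl [(4S,6Z)-4,5-dihydroxy-1-methoxy-2-oxo-6-(prop-2-en-1-yl)oct-6-en-1-yl]phosphonate | CCOP(=O)(OCC)C(OC)C(=O)C[C@H](O)C(O)/C(CC=C)=C\C
F2 | step 7 | diethyl {3-[(2S,3S,4R,5S)-5-(4-acetoxy-3-methoxyphenyl)-3-formyl-4-methyl-3-(prop-2-en-1-yl)oxolan-2-yl]-1-methoxy-2-oxopropyl}phosphonate | C=CC[C@@]1(C=O)[C@H](CC(=O)C(OC)P(=O)(OCC)OCC)O[C@H](c2ccc(OC(C)=O)c(OC)c2)[C@@H]1C
F3 | step 7 | 2-methoxy-4-[(2S,3R,3aR,7aS)-5-methoxy-3-methyl-6-oxo-3a-(prop-2-en-1-yl)-2,3,3a,6,7,7a-hexahydro-1-benzofuran-2-yl]phenyl acetate | C=CC[C@@]12C=C(OC)C(=O)C[C@@H]1O[C@H](c1ccc(OC(C)=O)c(OC)c1)[C@@H]2C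
F4 | step 7 | (2S,3R,3aR,7aS)-2-(4-hydroxy-3-methoxyphenyl)-5-methoxy-3-methyl-3a-(prop-2-en-1-yl)-3,3a,7,7a-tetrahydro-1-benzofuran-6(2H)-one | C=CC[C@@]12C=C(OC)C(=O)C[C@@H]1O[C@H](c1ccc(O)c(OC)c1)[C@@H]2C
F5 | step 5 | (3S,5Z)-3-[(3,4-dimethoxyphenyl)methoxy]-4-hydroxy-N-methoxy-N-methyl-5-(prop-2-en-1-yl)hept-5-enamide | CON(C)C(=O)C[C@H](OCc1ccc(OC)c(OC)c1)C(O)/C(CC=C)=C\C
F6 | step 5 | 2-[(4S)-2-(3,4-dimethoxyphenyl)-5-[(2Z)-hexa-2,5-dien-3-yl]-1,3-dioxolan-4-yl]-N-methoxy-N-methylacetamide | CON(C)C(=O)C[C@@H]1OC(c2ccc(OC)c(OC)c2)OC1/C(CC=C)=C\C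
F7 | step 8 | (4S,6Z)-4-[(3,4-dimethoxyphenyl)methoxy]-5-hydroxy-1-methoxy-6-(prop-2-en-1-yl)oct-6-en-2-one | COCC(=O)C[C@H](OCc1ccc(OC)c(OC)c1)C(O)/C(CC=C)=C\C
F8 | step 8 | 1-[(4S)-2-(3,4-dimethoxyphenyl)-5-[(2Z)-hexa-2,5-dien-3-yl]-1,3-dioxolan-4-yl]-3-methoxypropan-2-one | COCC(=O)C[C@@H]1OC(c2ccc(OC)c(OC)c2)OC1/C(CC=C)=C\C
F9 | step 8 | (2S,3S,4R,5S)-5-(3,4-dimethoxyphenyl)-2-(3-methoxy-2-oxopropyl)-4-methyl-3-(prop-2-en-1-yl)oxolane-3-carbaldehyde | C=CC[C@@]1(C=O)[C@H](CC(=O)COC)O[C@H](c2ccc(OC)c(OC)c2)[C@@H]1C
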